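**Retrosynthetic overview**

1. Target 17 ⇐ aldehyde 16 (reduction at C1) ⇐ epoxy ketone 13 by Eschenmoser–Tanabe fragmentation, which cuts ring bond C15–C1 and creates C14≡C15.
2. Feature used: numbering the chain from the carbinol carbon C1 to C21 and the furan carbons C22–C25, the stretch C1–C15 (CH2OH, twelve further CH2, C14≡C15) holds fifteen carbons, exactly one cyclopentadecanone ring. C15 already bears C16≡C17, so the fragmentation delivers the 1,3-diyne directly.
3. 13 ⇐ enynone 12 (nucleophilic epoxidation) ⇐ 2-bromoenone 11 + alkyne 6 (Sonogashira, bond C15–C16); 11 ⇐ enone 9 ⇐ cyclopentadecanone 7.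
4. 6 (C16–C25 and the ring oxygen) ⇐ furan 1 + 1-bromo-4-chlorobutane 2 (bond C21–C22) + lithium acetylide 5 (bond C17–C18).
5. Ring order: no ring is built. The furan is bought intact, and the fifteen-membered carbocycle is the only ring that changes, being opened in the key step.

Key step: step 8

Assumption (chemistry): compounds 10 and 13–15 are racemic with uncontrolled relative configuration, and the double-bond geometry of 8, 11 and 12 is not controlled. All of these elements are erased by step 8 at the latest, so their SMILES carry no stereodescriptors.

**Route**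

Step 1
Reactants: 1 furan; 2 1-bromo-4-chlorobutane
Product: 4 2-(4-chlorobutyl)furan, via 2-furyllithium 3 (not isolated)
Conditions: n-BuLi, THF, 0 °C (excess furan); then 2, 0 °C → rt
Reagents that add atoms: none
Why: Furan is lithiated at C2, its most acidic position, and 2-furyllithium displaces the bromide of 2 in an SN2 alkylation, the much poorer chloride leaving group being kept for step 2.

Step 2
Reactants: 4 2-(4-chlorobutyl)furan; 5 lithium acetylide–ethylenediamine complex
Product: 6 6-(furan-2-yl)hex-1-yne
Conditions: DMSO, NaI (cat.), 10 °C → rt
Reagents that add atoms: none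
Why: SN2 alkylation of an acetylide, in which the lithium acetylide complex in DMSO displaces the primary chloride (helped by in situ Finkelstein exchange) while the furan offers no acidic or electrophilic site under these conditions.

Step 3
Reactants: 7 cyclopentadecanone
Product: 8 1-(trimethylsilyloxy)cyclopentadec-1-ene
Conditions: TMSOTf, Et3N, CH2Cl2, 0 °C
Reagents that add atoms: trimethylsilyl trifluoromethanesulfonate, C[Si](C)(C)OS(=O)(=O)C(F)(F)F
Why: Soft enolisation with O-silylation of a symmetrical ketone can give only one constitutional silyl enol ether, whose double-bond geometry is irrelevant for the next step.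

Step 4
Reactants: 8 1-(trimethylsilyloxy)cyclopentadec-1-ene
Product: 9 (E)-cyclopentadec-2-en-1-one
Conditions: Pd(OAc)2 (10 mol %), O2 (1 atm), DMSO/THF, rt
Reagents that add atoms: none
Why: Saegusa–Ito oxidation, in which divalent palladium forms the palladium enolate with loss of the silyl group and β-hydride elimination gives the enone, oxygen returning zerovalent palladium to the divalent state; the large ring accommodates the E double bond that should dominate.

Step 5
Reactants: 9 (E)-cyclopentadec-2-en-1-one
Product: 11 2-bromocyclopentadec-2-en-1-one, via 2,3-dibromocyclopentadecan-1-one 10 (not isolated)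
Conditions: Br2, CH2Cl2, 0 °C; then Et3N, 0 °C → rt
Reagents that add atoms: bromine, BrBr
Why: Bromination–dehydrobromination, in which anti addition of bromine across the ring C2=C3 bond gives dibromide 10 and triethylamine then removes the acidic C2–H with loss of the C3 bromide (E1cB-type elimination), leaving the vinylic bromide at C2.

Step 6
Reactants: 11 2-bromocyclopentadec-2-en-1-one; 6 6-(furan-2-yl)hex-1-yne
Product: 12 2-[6-(furan-2-yl)hex-1-yn-1-yl]cyclopentadec-2-en-1-one
Conditions: Pd(PPh3)2Cl2 (5 mol %), CuI (10 mol %), Et3N, THF (degassed), rt → 45 °C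
Reagents that add atoms: none
Why: Sonogashira coupling, in which zerovalent palladium inserts into the electron-poor C(sp2)–Br bond of the α-bromoenone, the copper acetylide of 6 transmetalates and reductive elimination forms the C15–C16 bond (target numbering), a tertiary amine being used because primary or secondary amines would add to the bromoenone.

Step 7
Reactants: 12 2-[6-(furan-2-yl)hex-1-yn-1-yl]cyclopentadec-2-en-1-one
Product: 13 2-[6-(furan-2-yl)hex-1-yn-1-yl]-2,3-epoxycyclopentadecan-1-one (1-[6-(furan-2-yl)hex-1-yn-1-yl]-16-oxabicyclo[13.1.0]hexadecan-2-one, racemic)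
Conditions: 30% aq. H2O2, NaOH, MeOH/THF, 0 °C → rt
Reagents that add atoms: hydrogen peroxide, OO
Why: Weitz–Scheffer nucleophilic epoxidation, in which hydroperoxide anion adds to the enone β-carbon and the enolate closes on the O–O bond, a nucleophilic oxidant that spares the electron-rich furan and the alkyne (a peracid would not); the two new stereocentres form racemic and without diastereocontrol, which is harmless because step 8 destroys both.

Step 8
Reactants: 13 2-[6-(furan-2-yl)hex-1-yn-1-yl]-2,3-epoxycyclopentadecan-1-one
Product: 16 21-(furan-2-yl)henicosa-14,16-diynal, via 2,4-dinitrobenzenesulfonylhydrazone 14 (not isolated), via hydroxy azoalkene 15 (not isolated)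
Conditions: 2,4-(O2N)2C6H3SO2NHNH2 (1.0–1.05 equiv), THF, −15 °C; then pyridine (1 equiv), −15 °C → rt
Reagents that add atoms: none
Why: Proposed new method: the Eschenmoser–Tanabe fragmentation is established for 2-alkyl and 2-unsubstituted 2,3-epoxycycloalkanone arenesulfonylhydrazones (the closest known reaction type, including the 2,4-dinitrobenzenesulfonyl variant used when an aldehyde is released), and it is extended here to a 2-alkynyl epoxy ketone so that the alkyne it forms is conjugated from the outset. The ketone (future C14) condenses to hydrazone 14, pyridine removes the N–H, and the hydrazone nitrogen pushes open the adjacent epoxide C15–O bond to give hydroxy azoalkene 15; its alkoxide then collapses in a Grob-type fragmentation that makes the C1 aldehyde, cuts the C15–C1 ring bond, forms C14≡C15 and expels N2 and arenesulfinate. Because C15 already bears the C16≡C17 alkynyl group, the same event fixes the chain length, the terminal oxygen and the 1,3-diyne, and the slim alkynyl group should neither hinder hydrazone formation nor disfavour epoxide opening, which gives a conjugated enyne azo compound. No ring is closed and no stereocentre is formed, and since both stereocentres of 13 are destroyed all its stereoisomers converge on 16. The selectivity needed is the site of C–C cleavage, which is fixed by the epoxide lying α,β to the hydrazone, with the flexible fifteen-membered ring letting the breaking C15–C1 bond align with the azoalkene π system; the freed aldehyde is protected by using one equivalent of the dinitro reagent, whose hydrazones fragment at or below room temperature, and the buffered non-acidic medium spares the furan.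

Step 9
Reactants: 16 21-(furan-2-yl)henicosa-14,16-diynal
Product: 17 21-(furan-2-yl)henicosa-14,16-diyn-1-ol (target)
Conditions: NaBH4, MeOH/THF, 0 °C
Reagents that add atoms: none
Why: Chemoselective borohydride reduction (1,2-hydride addition) of the aldehyde to the primary alcohol, the conjugated diyne and the furan being inert to NaBH4 and no stereocentre being created.

**Compound list**

1 | furan | c1ccoc1 | starting material
2 | 1-bromo-4-chlorobutane | ClCCCCBr | starting material
3 | 2-furyllithium | [Li]c1ccco1 | intermediate (not isolated)
4 | 2-(4-chlorobutyl)furan | ClCCCCc1ccco1 | intermediate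
5 | lithium acetylide–ethylenediamine complex | [Li]C#C.NCCN | starting material
6 | 6-(furan-2-yl)hex-1-yne | C#CCCCCc1ccco1 | intermediate
7 | cyclopentadecanone | O=C1CCCCCCCCCCCCCC1 | starting material
8 | 1-(trimethylsilyloxy)cyclopentadec-1-ene (geometry not controlled) | C[Si](C)(C)OC1=CCCCCCCCCCCCCC1 | intermediate
9 | (E)-cyclopentadec-2-en-1-one | O=C1/C=C/CCCCCCCCCCCC1 | intermediate
10 | 2,3-dibromocyclopentadecan-1-one (racemic) | O=C1C(Br)C(Br)CCCCCCCCCCCC1 | intermediate (not isolated)
11 | 2-bromocyclopentadec-2-en-1-one (geometry not controlled) | O=C1C(Br)=CCCCCCCCCCCCC1 | intermediate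
12 | 2-[6-(furan-2-yl)hex-1-yn-1-yl]cyclopentadec-2-en-1-one (geometry not controlled) | O=C1C(C#CCCCCc2ccco2)=CCCCCCCCCCCCC1 | intermediate
13 | 2-[6-(furan-2-yl)hex-1-yn-1-yl]-2,3-epoxycyclopentadecan-1-one (racemic, either diastereomer) | O=C1C2(C#CCCCCc3ccco3)OC2CCCCCCCCCCCC1 | intermediate
14 | 2,4-dinitrobenzenesulfonylhydrazone of 13 | O=S(=O)(NN=C2C3(C#CCCCCc4ccco4)OC3CCCCCCCCCCCC2)c1ccc(cc1[N+](=O)[O-])[N+](=O)[O-] | intermediate (not isolated)
15 | 2-[6-(furan-2-yl)hex-1-yn-1-yl]-3-[(2,4-dinitrophenyl)sulfonyldiazenyl]cyclopentadec-2-en-1-ol | O=S(=O)(N=NC2=C(C#CCCCCc3ccco3)C(O)CCCCCCCCCCCC2)c1ccc(cc1[N+](=O)[O-])[N+](=O)[O-] | intermediate (not isolated)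
16 | 21-(furan-2-yl)henicosa-14,16-diynal | O=CCCCCCCCCCCCCC#CC#CCCCCc1ccco1 | intermediate
17 | 21-(furan-2-yl)henicosa-14,16-diyn-1-ol | OCCCCCCCCCCCCCC#CC#CCCCCc1ccco1 | target

**Summary**

Total step count: 9. Longest linear sequence: 7 steps (cyclopentadecanone 7 to target 17, steps 3–9); the alkyne arm (steps 1–2) joins at step 6.

Steps most likely to fail:

1. Step 8 (proposed extension of the fragmentation). Condensation may stall beside the fully substituted epoxide carbon. The conjugated azoalkene may be intercepted before it fragments, by sulfinate or hydrazide addition or by attack of nitrogen on the neighbouring alkyne. The liberated aldehyde may condense with remaining hydrazide. The fallback builds the diyne by a copper-mediated coupling and keeps the ring-to-chain fragmentation only for the C1–C15 half, where it is established chemistry. It sets out from enone 9 and alkyne 6. Alkaline hydrogen peroxide (H2O2, NaOH, MeOH) would convert 9 into 2,3-epoxycyclopentadecan-1-one F1. 2,4-Dinitrobenzenesulfonylhydrazide and pyridine in THF would give its 2,4-dinitrobenzenesulfonylhydrazone F2, which would fragment in the flask to pentadec-14-ynal F3. NaBH4 would then give pentadec-14-yn-1-ol F4. N-Bromosuccinimide with catalytic AgNO3 in acetone would give 15-bromopentadec-14-yn-1-ol F5; the bromine is placed on this partner because the furan of 6 would itself be brominated. Cadiot–Chodkiewicz coupling of F5 with 6 (CuCl, NH2OH·HCl, aqueous n-BuNH2, MeOH, 0 °C) would form C15–C16 and come back to the route at target 17.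

2. Step 7 (nucleophilic epoxidation). Conjugate addition of hydroperoxide to the α,β-disubstituted and possibly twisted macrocyclic enone may be slow, so that base-mediated degradation takes over. The fallback sets out from 12 and replaces conjugate epoxidation by a hydroxyl-directed one. Luche reduction (NaBH4, CeCl3·7H2O, MeOH) would give 2-[6-(furan-2-yl)hex-1-yn-1-yl]cyclopentadec-2-en-1-ol F6. Epoxidation with VO(acac)2 and t-BuOOH, delivered to the allylic alkene by the hydroxyl group and sparing the furan, would give 2-[6-(furan-2-yl)hex-1-yn-1-yl]-2,3-epoxycyclopentadecan-1-ol F7. Dess–Martin periodinane would then oxidise F7 and come back to the route at 13.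

3. Step 6 (Sonogashira coupling). Oxidative addition into the hindered α-bromoenone may lag behind copper-mediated homocoupling of the alkyne or amine-induced decomposition of the bromoenone. The fallback forms the C15–C16 bond by carbonyl addition and sets out from ketone 7 and alkyne 6. Riley oxidation (SeO2, dioxane/H2O, reflux) would give cyclopentadecane-1,2-dione F8. Alkyne 6 would be deprotonated with n-BuLi (THF, −78 °C) to [6-(furan-2-yl)hex-1-yn-1-yl]lithium F9, and one equivalent would add to one carbonyl of F8 to give 2-hydroxy-2-[6-(furan-2-yl)hex-1-yn-1-yl]cyclopentadecan-1-one F10. Dehydration with the Burgess reagent can only proceed toward the ring CH2 and would come back to the route at 12.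

Further compounds
F1 | step 8 | 2,3-epoxycyclopentadecan-1-one (racemic) | O=C1C2OC2CCCCCCCCCCCC1
F2 | step 8 | 2,4-dinitrobenzenesulfonylhydrazone of 2,3-epoxycyclopentadecan-1-one | O=S(=O)(NN=C2C3OC3CCCCCCCCCCCC2)c1ccc(cc1[N+](=O)[O-])[N+](=O)[O-]
F3 | step 8 | pentadec-14-ynal | O=CCCCCCCCCCCCCC#C
F4 | step 8 | pentadec-14-yn-1-ol | OCCCCCCCCCCCCCC#C
F5 | step 8 | 15-bromopentadec-14-yn-1-ol | OCCCCCCCCCCCCCC#CBr
F6 | step 7 | 2-[6-(furan-2-yl)hex-1-yn-1-yl]cyclopentadec-2-en-1-ol (racemic) | OC1C(C#CCCCCc2ccco2)=CCCCCCCCCCCCC1
F7 | step 7 | 2-[6-(furan-2-yl)hex-1-yn-1-yl]-2,3-epoxycyclopentadecan-1-ol (racemic) | OC1C2(C#CCCCCc3ccco3)OC2CCCCCCCCCCCC1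
F8 | step 6 | cyclopentadecane-1,2-dione | O=C1C(=O)CCCCCCCCCCCCC1
F9 | step 6 | [6-(furan-2-yl)hex-1-yn-1-yl]lithium | [Li]C#CCCCCc1ccco1
F10 | step 6 | 2-hydroxy-2-[6-(furan-2-yl)hex-1-yn-1-yl]cyclopentadecan-1-one (racemic) | O=C1C(O)(C#CCCCCc2ccco2)CCCCCCCCCCCCC1
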